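**Retrosynthetic overview**

1. Tandyukisin C ⇐ acylation of the C5 hydroxyl of a 5,6-diol with 3-methylglutaconic anhydride; diol ⇐ syn-dihydroxylation of C5=C6; 3-hydroxypropanoyl ketone ⇐ C1 carboxylic acid (MeLi, then formaldehyde aldol).
2. Ring B ⇐ ring-closing metathesis of a C4a vinyl arm and a C8a pent-4-en-2-yl arm on ring A (second carbocycle).
3. Feature the plan rests on: in ring A the carboxyl carbon on C1, then C1, C2 and the C3=C4 alkene make up a γ,δ-unsaturated acid. It is cut at C1–C2 by a ring-contracting Ireland–Claisen shift of a δ-lactone (acyl C–O–C4) carrying an E-alkenyl arm on C4 (first carbocycle; sets C1 and C2).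
4. Lactone ⇐ C1 methylation, C5 acyl → vinyl, lactonisation of C4–OH onto a thioester; C4/C4a ⇐ auxiliary-controlled syn-aldol with (2E,4R)-4-methylhex-2-enal; C8a ⇐ iminium-catalysed Mukaiyama–Michael addition to (2E,4R)-4-methylhepta-2,6-dienal; C8 ⇐ auxiliary allylation.
5. Ring order: temporary δ-lactone → ring A (key step) → ring B (metathesis).

Key step: step 16

Remark on names: locants C1–C8a follow the decalin numbering of the target throughout, also for monocyclic and acyclic intermediates.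

Assumption: the (2R,5R)-imidazolidinone is taken to expose the Si face at C3 of the E-iminium ion of 5, mirroring the established Re-face addition to β-alkyl enals with its (2S,5S) antipode; if the sense were the reverse, the (2S,5S) catalyst would be used.

**Step 1**
Reactants: 1 (4S)-4-benzyl-3-propanoyl-1,3-oxazolidin-2-one
Product: 2 (4S)-4-benzyl-3-[(2R)-2-methylpent-4-enoyl]-1,3-oxazolidin-2-one
Conditions: NaHMDS, THF, −78 °C; allyl iodide, −78 → −45 °C
Reagents that add atoms: allyl iodide, C=CCI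
Why: Auxiliary-controlled enolate alkylation; the chelated Z-sodium enolate is allylated on the face away from the benzyl group, which sets C8 (R).

**Step 2**
Reactants: 2 (4S)-4-benzyl-3-[(2R)-2-methylpent-4-enoyl]-1,3-oxazolidin-2-one
Product: 3 (2R)-2-methylpent-4-en-1-ol
Conditions: LiBH4, H2O (1 equiv), Et2O, 0 °C
Reagents that add atoms: none
Why: Reductive cleavage of the N-acyl oxazolidinone by borohydride leaves the α-stereocentre untouched and returns the auxiliary.

**Step 3**
Reactants: 3 (2R)-2-methylpent-4-en-1-ol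
Product: 5 (2E,4R)-4-methylhepta-2,6-dienal, via (2R)-2-methylpent-4-enal 4 (not isolated)
Conditions: PhI(OAc)2, TEMPO (10 mol %), CH2Cl2, rt; then Ph3P=CHCHO, 40 °C
Reagents that add atoms: (triphenylphosphoranylidene)acetaldehyde, O=CC=P(c1ccccc1)(c1ccccc1)c1ccccc1
Why: Nitroxyl-catalysed alcohol oxidation followed in the same flask by a Wittig reaction with a stabilised ylide should give the E enal and spares the volatile, epimerisable aldehyde from isolation.

**Step 4**
Reactants: 6 S-tert-butyl ethanethioate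
Product: 7 tert-butyl{[1-(tert-butylsulfanyl)ethenyl]oxy}dimethylsilane
Conditions: LDA, THF, −78 °C; TBSCl, DMPU, −78 °C → rt
Reagents that add atoms: tert-butyldimethylsilyl chloride, CC(C)(C)[Si](C)(C)Cl
Why: O-silylation of the thioester lithium enolate gives the silyl ketene thioacetal that serves as the acetate nucleophile.

**Step 5**
Reactants: 5 (2E,4R)-4-methylhepta-2,6-dienal; 7 tert-butyl{[1-(tert-butylsulfanyl)ethenyl]oxy}dimethylsilane
Product: 8 S-tert-butyl (3S,4R)-4-methyl-3-(2-oxoethyl)hept-6-enethioate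
Conditions: (2R,5R)-5-benzyl-2-tert-butyl-3-methylimidazolidin-4-one·Cl3CCO2H (20 mol %), CH2Cl2, H2O (2 equiv), −78 → −40 °C
Reagents that add atoms: water, O
Why: Iminium-catalysed Mukaiyama–Michael addition; the ketene thioacetal adds to C3 of the E-iminium ion on the face left open by the catalyst benzyl group (Si face), which sets C8a under catalyst control, the weakly biased C8 centre (methyl against allyl) not being expected to override it.

**Step 6**
Reactants: 8 S-tert-butyl (3S,4R)-4-methyl-3-(2-oxoethyl)hept-6-enethioate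
Product: 9 (3S,4R)-3-[2-(tert-butylsulfanyl)-2-oxoethyl]-4-methylhept-6-enoic acid
Conditions: NaClO2, NaH2PO4, 2-methylbut-2-ene, t-BuOH/H2O, 0 °C → rt
Reagents that add atoms: sodium chlorite, [Na+].[O-]Cl=O
Why: Pinnick oxidation converts the aldehyde into the acid without touching the thioester, the terminal alkene or the β-stereocentre.

**Step 7**
Reactants: 9 (3S,4R)-3-[2-(tert-butylsulfanyl)-2-oxoethyl]-4-methylhept-6-enoic acid; 10 (4S)-4-benzyl-1,3-oxazolidin-2-one
Product: 12 S-tert-butyl (3S,4R)-3-{2-[(4S)-4-benzyl-2-oxo-1,3-oxazolidin-3-yl]-2-oxoethyl}-4-methylhept-6-enethioate, via mixed pivalic anhydride 11 (not isolated)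
Conditions: PivCl, Et3N, THF, −20 °C; then 10, LiCl, rt
Reagents that add atoms: none
Why: N-acylation of the oxazolidinone through the mixed pivalic anhydride under the mild lithium chloride/amine protocol, which the hindered thioester should tolerate.

**Step 8**
Reactants: 13 (2S)-3-bromo-2-methylpropan-1-ol
Product: 14 (2R)-2-methylbutan-1-ol
Conditions: MeMgBr (3 equiv), Li2CuCl4 (5 mol %), THF, −78 → 0 °C
Reagents that add atoms: methylmagnesium bromide, C[Mg]Br
Why: Copper-catalysed Grignard cross-coupling (Kochi coupling) of the primary bromide, run on the magnesium alkoxide formed by the first equivalent; the stereocentre is not involved and only its descriptor changes.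

**Step 9**
Reactants: 14 (2R)-2-methylbutan-1-ol
Product: 16 (2E,4R)-4-methylhex-2-enal, via (2R)-2-methylbutanal 15 (not isolated)
Conditions: PhI(OAc)2, TEMPO (10 mol %), CH2Cl2, rt; then Ph3P=CHCHO, 40 °C
Reagents that add atoms: (triphenylphosphoranylidene)acetaldehyde, O=CC=P(c1ccccc1)(c1ccccc1)c1ccccc1
Why: The same one-flask nitroxyl oxidation and E-selective Wittig homologation as in step 3 delivers the enal that carries the (R)-sec-butyl centre.

**Step 10**
Reactants: 12 S-tert-butyl (3S,4R)-3-{2-[(4S)-4-benzyl-2-oxo-1,3-oxazolidin-3-yl]-2-oxoethyl}-4-methylhept-6-enethioate; 16 (2E,4R)-4-methylhex-2-enal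
Product: 18 S-tert-butyl (3S,4R)-3-[(2S,3R,4E,6R)-1-[(4S)-4-benzyl-2-oxo-1,3-oxazolidin-3-yl]-3-hydroxy-6-methyl-1-oxooct-4-en-2-yl]-4-methylhept-6-enethioate, via Z-dibutylboron enolate 17 (not isolated)
Conditions: Bu2BOTf (1.05 equiv), Et3N, CH2Cl2, −78 → 0 °C; 16, −78 → 0 °C; pH 7 buffer, MeOH, H2O2
Reagents that add atoms: none
Why: Evans syn-aldol reaction; the Z-boron enolate of the imide (formed much faster than any thioester enolate) adds 1,2 to the enal through a chair Zimmerman–Traxler transition state on the face dictated by the (S)-benzyl auxiliary, which sets C4a (S) and C4 (R).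

**Step 11**
Reactants: 18 (aldol adduct)
Product: 19 (4S)-4-benzyl-3-{(2R,3S,4S)-2-[(1E,3R)-3-methylpent-1-en-1-yl]-6-oxo-4-[(2R)-pent-4-en-2-yl]oxane-3-carbonyl}-1,3-oxazolidin-2-one
Conditions: AgOCOCF3, Na2HPO4, PhMe/MeCN, rt
Reagents that add atoms: none
Why: Thiophilic silver(I) activation of the S-tert-butyl thioester lets the C4 hydroxyl close the δ-lactone (6-exo-trig acyl substitution) under non-basic conditions that avoid retro-aldol cleavage.

**Step 12**
Reactants: 19 (lactone imide)
Product: 20 (4S,5R,6R)-5-(hydroxymethyl)-6-[(1E,3R)-3-methylpent-1-en-1-yl]-4-[(2R)-pent-4-en-2-yl]oxan-2-one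
Conditions: NaBH4, THF/H2O (4:1), 0 °C
Reagents that add atoms: none
Why: Borohydride reduction of the activated N-acyl oxazolidinone to the primary alcohol is expected to outpace attack on the unactivated δ-lactone at 0 °C, and the equatorial CH2OH group cannot easily reach the lactone carbonyl for translactonisation.

**Step 13**
Reactants: 20 (hydroxymethyl lactone)
Product: 21 (2R,3S,4S)-2-[(1E,3R)-3-methylpent-1-en-1-yl]-6-oxo-4-[(2R)-pent-4-en-2-yl]oxane-3-carbaldehyde
Conditions: Dess–Martin periodinane, CH2Cl2, 0 °C → rt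
Reagents that add atoms: none
Why: Dess–Martin oxidation gives the aldehyde under non-basic conditions, so neither β-elimination of the lactone oxygen nor loss of the equatorial (thermodynamically favoured) C4a configuration is expected.

**Step 14**
Reactants: 21 (lactone aldehyde)
Product: 22 (4S,5S,6R)-5-ethenyl-6-[(1E,3R)-3-methylpent-1-en-1-yl]-4-[(2R)-pent-4-en-2-yl]oxan-2-one
Conditions: Zn, CH2Br2, TiCl4, THF/CH2Cl2, 0 °C
Reagents that add atoms: dibromomethane, BrCBr
Why: Takai–Lombardo methylenation turns the aldehyde into the C4a vinyl group with a non-basic zinc–titanium carbenoid that leaves the lactone carbonyl and the α-stereocentre alone.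

**Step 15**
Reactants: 22 (vinyl lactone)
Product: 24 (3R,4S,5S,6R)-5-ethenyl-3-methyl-6-[(1E,3R)-3-methylpent-1-en-1-yl]-4-[(2R)-pent-4-en-2-yl]oxan-2-one, via lactone lithium enolate 23 (not isolated)
Conditions: LDA, THF, −78 °C; MeI, −78 → −40 °C
Reagents that add atoms: iodomethane, CI
Why: Lactone enolate alkylation; methyl iodide should approach anti to the neighbouring C8a substituent to give the trans C1 methyl lactone, a centre that the next step erases in any case.

**Step 16**
Reactants: 24 (3R,4S,5S,6R)-5-ethenyl-3-methyl-6-[(1E,3R)-3-methylpent-1-en-1-yl]-4-[(2R)-pent-4-en-2-yl]oxan-2-one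
Product: 27 (1S,2S,5R,6S)-2-[(2R)-butan-2-yl]-5-ethenyl-1-methyl-6-[(2R)-pent-4-en-2-yl]cyclohex-3-ene-1-carboxylic acid, via silyl ketene acetal 25 (not isolated), via silyl ester 26 (not isolated)
Conditions: LDA, THF, −78 °C; TBSCl, DMPU, −78 °C → rt; PhMe, 110 °C; then 1 M HCl, THF, rt
Reagents that add atoms: none
Why: LDA removes the C1 hydrogen and TBSCl traps the enolate on oxygen to give the cyclic ketene acetal 25, whose geometry is fixed by the ring; on heating, the O–C(OSi)=C1 and C4–C3=C2 units undergo a concerted suprafacial [3,3] shift (Ireland–Claisen rearrangement, the known ring-contracting variant that turns alkenyl lactones into cycloalkenecarboxylic acids), forming C1–C2, breaking C4–O and moving the alkene to C3=C4, after which silyl ester 26 is hydrolysed. Ring A (C1, C2, C3, C4, C4a, C8a) closes as the lactone opens: the E-alkenyl arm on C4 folds across the lactone, and the six reacting atoms can only adopt a boat, bicyclo[2.2.2]octane-like transition state. C2 is set by chirality transfer from C4, because the E alkene holds the sec-butyl group in the outer position of the allyl unit and C1 bonds to the allyl face from which the C4–O bond departs. C1 is set because the tethered arm can reach only one face of the planar acetal carbon, so the carboxyl carbon ends cis to the sec-butyl group and the methyl trans. The step needs O- rather than C-silylation and a reachable boat; the monocyclic lactone with trans C4a and C8a arms can flex into it, and the C4a vinyl group offers no competing [3,3] path because it is not attached to the oxygen-bearing carbon.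

**Step 17**
Reactants: 27 (ring A acid)
Product: 28 (1S,2S,4aR,8R,8aS)-2-[(2R)-butan-2-yl]-1,8-dimethyl-1,2,4a,7,8,8a-hexahydronaphthalene-1-carboxylic acid
Conditions: Grubbs second-generation catalyst (5 mol %), CH2Cl2 (5 mM), 40 °C
Reagents that add atoms: none
Why: Ring-closing metathesis of the two terminal alkenes, held trans on ring A, closes ring B (six-membered, C5=C6) as the trans-fused octalin with loss of ethene; the endocyclic C3=C4 bond and the free acid are inert.

**Step 18**
Reactants: 28 (octalin acid)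
Product: 29 1-[(1S,2S,4aR,8R,8aS)-2-[(2R)-butan-2-yl]-1,8-dimethyl-1,2,4a,7,8,8a-hexahydronaphthalen-1-yl]ethan-1-one
Conditions: MeLi (4 equiv), Et2O, 0 °C → rt; then H2O
Reagents that add atoms: methyllithium, [Li]C
Why: Addition of methyllithium to the lithium carboxylate gives a gem-dialkoxide that collapses to the methyl ketone only on work-up, the standard route from hindered acids to methyl ketones.

**Step 19**
Reactants: 29 (methyl ketone)
Product: 31 1-[(1S,2S,4aR,8R,8aS)-2-[(2R)-butan-2-yl]-1,8-dimethyl-1,2,4a,7,8,8a-hexahydronaphthalen-1-yl]-3-hydroxypropan-1-one, via ketone lithium enolate 30 (not isolated)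
Conditions: LDA, THF, −78 °C; CH2O (gas, from paraformaldehyde), −78 → −30 °C; H2O
Reagents that add atoms: formaldehyde, C=O
Why: Aldol addition of the only possible enolate (C1 is quaternary) to monomeric formaldehyde installs the 3-hydroxypropanoyl chain.

**Step 20**
Reactants: 31 (β-hydroxy ketone)
Product: 32 3-[(tert-butyldimethylsilyl)oxy]-1-[(1S,2S,4aR,8R,8aS)-2-[(2R)-butan-2-yl]-1,8-dimethyl-1,2,4a,7,8,8a-hexahydronaphthalen-1-yl]propan-1-one
Conditions: TBSCl, imidazole, DMF, 0 °C → rt
Reagents that add atoms: tert-butyldimethylsilyl chloride, CC(C)(C)[Si](C)(C)Cl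
Why: Silylation masks the primary alcohol so that it cannot compete in the later acylation.

**Step 21**
Reactants: 32 (silyl ether diene)
Product: 33 3-[(tert-butyldimethylsilyl)oxy]-1-[(1S,2S,4aR,5S,6R,8R,8aS)-2-[(2R)-butan-2-yl]-5,6-dihydroxy-1,8-dimethyl-1,2,4a,5,6,7,8,8a-octahydronaphthalen-1-yl]propan-1-one
Conditions: K2OsO4·2H2O (2 mol %), NMO, acetone/H2O (5:1), 0 °C → rt
Reagents that add atoms: N-methylmorpholine N-oxide, C[N+]1([O-])CCOCC1; water, O
Why: Upjohn syn-dihydroxylation; osmium tetroxide should take the C5=C6 bond (C3=C4 is screened on one face by the axial C1 methyl and on the other by the C2 sec-butyl group) anti to the pseudo-equatorial allylic C4a–C4 bond, that is on the C4a–H face, which sets C5 (S) and C6 (R).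

**Step 22**
Reactants: 34 3-methylglutaconic acid (E/Z mixture)
Product: 35 3-methylglutaconic anhydride (4-methyl-2H-pyran-2,6(3H)-dione)
Conditions: Ac2O, 60 °C; evaporation
Reagents that add atoms: none
Why: Dehydrative cyclisation with acetic anhydride; the E acid isomerises through its enol form under these conditions, so both isomers converge on the cis cyclic anhydride.

**Step 23**
Reactants: 33 (5,6-diol); 35 3-methylglutaconic anhydride
Product: 37 (2Z)-5-{[(1S,2S,4aR,5S,6R,8R,8aS)-2-[(2R)-butan-2-yl]-1-{3-[(tert-butyldimethylsilyl)oxy]propanoyl}-6-hydroxy-1,8-dimethyl-1,2,4a,5,6,7,8,8a-octahydronaphthalen-5-yl]oxy}-3-methyl-5-oxopent-2-enoic acid, via dibutylstannylene acetal 36 (not isolated)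
Conditions: Bu2SnO, PhMe, reflux (−H2O); then 35, PhMe/CH2Cl2, 0 °C → rt; aq. KHSO4
Reagents that add atoms: none
Why: Stannylene acetal-mediated regioselective acylation; the stannylene of the cis-diol reacts at the equatorial C5 oxygen, which opens the anhydride at its more electrophilic non-conjugated carbonyl, so the ester sits on the CH2 terminus and the Z conjugated acid is released.

**Step 24**
Reactants: 37 (silyl ether of the target)
Product: 38 tandyukisin C
Conditions: HF·pyridine, pyridine, THF, 0 °C → rt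
Reagents that add atoms: none
Why: Fluoride-mediated desilylation under buffered, weakly acidic conditions should free the primary alcohol without acyl migration or retro-aldol cleavage.

**Compound list**

1 | (4S)-4-benzyl-3-propanoyl-1,3-oxazolidin-2-one | CCC(=O)N1[C@@H](Cc2ccccc2)COC1=O | starting material
2 | (4S)-4-benzyl-3-[(2R)-2-methylpent-4-enoyl]-1,3-oxazolidin-2-one | C=CC[C@@H](C)C(=O)N1[C@@H](Cc2ccccc2)COC1=O | intermediate
3 | (2R)-2-methylpent-4-en-1-ol | C=CC[C@@H](C)CO | intermediate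
4 | (2R)-2-methylpent-4-enal (not isolated) | C=CC[C@@H](C)C=O | intermediate
5 | (2E,4R)-4-methylhepta-2,6-dienal | C=CC[C@@H](C)/C=C/C=O | intermediate
6 | S-tert-butyl ethanethioate | CC(=O)SC(C)(C)C | starting material
7 | tert-butyl{[1-(tert-butylsulfanyl)ethenyl]oxy}dimethylsilane | C=C(SC(C)(C)C)O[Si](C)(C)C(C)(C)C | intermediate
8 | S-tert-butyl (3S,4R)-4-methyl-3-(2-oxoethyl)hept-6-enethioate | CC(C)(C)SC(=O)C[C@H](CC=O)[C@H](C)CC=C | intermediate
9 | (3S,4R)-3-[2-(tert-butylsulfanyl)-2-oxoethyl]-4-methylhept-6-enoic acid | CC(C)(C)SC(=O)C[C@H](CC(=O)O)[C@H](C)CC=C | intermediate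
10 | (4S)-4-benzyl-1,3-oxazolidin-2-one | O=C1N[C@@H](Cc2ccccc2)CO1 | starting material
11 | mixed anhydride of 9 with pivalic acid (not isolated) | CC(C)(C)SC(=O)C[C@H](CC(=O)OC(=O)C(C)(C)C)[C@H](C)CC=C | intermediate
12 | S-tert-butyl (3S,4R)-3-{2-[(4S)-4-benzyl-2-oxo-1,3-oxazolidin-3-yl]-2-oxoethyl}-4-methylhept-6-enethioate | CC(C)(C)SC(=O)C[C@H](CC(=O)N1[C@@H](Cc2ccccc2)COC1=O)[C@H](C)CC=C | intermediate
13 | (2S)-3-bromo-2-methylpropan-1-ol | BrC[C@@H](C)CO | starting material
14 | (2R)-2-methylbutan-1-ol | CC[C@@H](C)CO | intermediate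
15 | (2R)-2-methylbutanal (not isolated) | CC[C@@H](C)C=O | intermediate
16 | (2E,4R)-4-methylhex-2-enal | CC[C@@H](C)/C=C/C=O | intermediate
17 | Z-dibutylboron enolate of 12 (not isolated) | CC(C)(C)SC(=O)C[C@H](/C=C(\OB(CCCC)CCCC)N1[C@@H](Cc2ccccc2)COC1=O)[C@H](C)CC=C | intermediate
18 | S-tert-butyl (3S,4R)-3-[(2S,3R,4E,6R)-1-[(4S)-4-benzyl-2-oxo-1,3-oxazolidin-3-yl]-3-hydroxy-6-methyl-1-oxooct-4-en-2-yl]-4-methylhept-6-enethioate | CC[C@@H](C)/C=C/[C@@H](O)[C@@H](C(=O)N1[C@@H](Cc2ccccc2)COC1=O)[C@H]([C@H](C)CC=C)CC(=O)SC(C)(C)C | intermediate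
19 | (4S)-4-benzyl-3-{(2R,3S,4S)-2-[(1E,3R)-3-methylpent-1-en-1-yl]-6-oxo-4-[(2R)-pent-4-en-2-yl]oxane-3-carbonyl}-1,3-oxazolidin-2-one | CC[C@@H](C)/C=C/[C@@H]1[C@@H](C(=O)N2[C@@H](Cc3ccccc3)COC2=O)[C@H]([C@H](C)CC=C)CC(=O)O1 | intermediate
20 | (4S,5R,6R)-5-(hydroxymethyl)-6-[(1E,3R)-3-methylpent-1-en-1-yl]-4-[(2R)-pent-4-en-2-yl]oxan-2-one | CC[C@@H](C)/C=C/[C@@H]1[C@@H](CO)[C@H]([C@H](C)CC=C)CC(=O)O1 | intermediate
21 | (2R,3S,4S)-2-[(1E,3R)-3-methylpent-1-en-1-yl]-6-oxo-4-[(2R)-pent-4-en-2-yl]oxane-3-carbaldehyde | CC[C@@H](C)/C=C/[C@@H]1[C@@H](C=O)[C@H]([C@H](C)CC=C)CC(=O)O1 | intermediate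
22 | (4S,5S,6R)-5-ethenyl-6-[(1E,3R)-3-methylpent-1-en-1-yl]-4-[(2R)-pent-4-en-2-yl]oxan-2-one | CC[C@@H](C)/C=C/[C@@H]1[C@@H](C=C)[C@H]([C@H](C)CC=C)CC(=O)O1 | intermediate
23 | lithium enolate of 22 (not isolated) | CC[C@@H](C)/C=C/[C@@H]1[C@@H](C=C)[C@H]([C@H](C)CC=C)C=C(O[Li])O1 | intermediate
24 | (3R,4S,5S,6R)-5-ethenyl-3-methyl-6-[(1E,3R)-3-methylpent-1-en-1-yl]-4-[(2R)-pent-4-en-2-yl]oxan-2-one (key-step precursor) | CC[C@@H](C)/C=C/[C@@H]1[C@@H](C=C)[C@H]([C@H](C)CC=C)[C@@H](C)C(=O)O1 | intermediate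
25 | tert-butyl({(2R,3S,4S)-3-ethenyl-5-methyl-2-[(1E,3R)-3-methylpent-1-en-1-yl]-4-[(2R)-pent-4-en-2-yl]-3,4-dihydro-2H-pyran-6-yl}oxy)dimethylsilane (not isolated) | CC[C@@H](C)/C=C/[C@@H]1[C@@H](C=C)[C@H]([C@H](C)CC=C)C(C)=C(O[Si](C)(C)C(C)(C)C)O1 | intermediate
26 | tert-butyldimethylsilyl ester of 27 (not isolated) | CC[C@@H](C)[C@H]1C=C[C@@H](C=C)[C@H]([C@H](C)CC=C)[C@@]1(C)C(=O)O[Si](C)(C)C(C)(C)C | intermediate
27 | (1S,2S,5R,6S)-2-[(2R)-butan-2-yl]-5-ethenyl-1-methyl-6-[(2R)-pent-4-en-2-yl]cyclohex-3-ene-1-carboxylic acid (key-step product) | CC[C@@H](C)[C@H]1C=C[C@@H](C=C)[C@H]([C@H](C)CC=C)[C@@]1(C)C(=O)O | intermediate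
28 | (1S,2S,4aR,8R,8aS)-2-[(2R)-butan-2-yl]-1,8-dimethyl-1,2,4a,7,8,8a-hexahydronaphthalene-1-carboxylic acid | CC[C@@H](C)[C@H]1C=C[C@H]2C=CC[C@@H](C)[C@@H]2[C@@]1(C)C(=O)O | intermediate
29 | 1-[(1S,2S,4aR,8R,8aS)-2-[(2R)-butan-2-yl]-1,8-dimethyl-1,2,4a,7,8,8a-hexahydronaphthalen-1-yl]ethan-1-one | CC[C@@H](C)[C@H]1C=C[C@H]2C=CC[C@@H](C)[C@@H]2[C@@]1(C)C(C)=O | intermediate
30 | lithium enolate of 29 (not isolated) | CC[C@@H](C)[C@H]1C=C[C@H]2C=CC[C@@H](C)[C@@H]2[C@@]1(C)C(=C)O[Li] | intermediate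
31 | 1-[(1S,2S,4aR,8R,8aS)-2-[(2R)-butan-2-yl]-1,8-dimethyl-1,2,4a,7,8,8a-hexahydronaphthalen-1-yl]-3-hydroxypropan-1-one | CC[C@@H](C)[C@H]1C=C[C@H]2C=CC[C@@H](C)[C@@H]2[C@@]1(C)C(=O)CCO | intermediate
32 | tert-butyldimethylsilyl ether of 31 | CC[C@@H](C)[C@H]1C=C[C@H]2C=CC[C@@H](C)[C@@H]2[C@@]1(C)C(=O)CCO[Si](C)(C)C(C)(C)C | intermediate
33 | 3-[(tert-butyldimethylsilyl)oxy]-1-[(1S,2S,4aR,5S,6R,8R,8aS)-2-[(2R)-butan-2-yl]-5,6-dihydroxy-1,8-dimethyl-1,2,4a,5,6,7,8,8a-octahydronaphthalen-1-yl]propan-1-one | CC[C@@H](C)[C@H]1C=C[C@H]2[C@H](O)[C@H](O)C[C@@H](C)[C@@H]2[C@@]1(C)C(=O)CCO[Si](C)(C)C(C)(C)C | intermediate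
34 | 3-methylglutaconic acid (3-methylpent-2-enedioic acid, E/Z mixture) | CC(CC(=O)O)=CC(=O)O | starting material
35 | 3-methylglutaconic anhydride (4-methyl-2H-pyran-2,6(3H)-dione) | CC1=CC(=O)OC(=O)C1 | intermediate
36 | 5,6-O-dibutylstannylene acetal of 33 (not isolated) | CC[C@@H](C)[C@H]1C=C[C@H]2[C@@H]3O[Sn](CCCC)(CCCC)O[C@@H]3C[C@@H](C)[C@@H]2[C@@]1(C)C(=O)CCO[Si](C)(C)C(C)(C)C | intermediate
37 | tert-butyldimethylsilyl ether of tandyukisin C (primary hydroxyl silylated) | CC[C@@H](C)[C@H]1C=C[C@H]2[C@H](OC(=O)C/C(C)=C\C(=O)O)[C@H](O)C[C@@H](C)[C@@H]2[C@@]1(C)C(=O)CCO[Si](C)(C)C(C)(C)C | intermediate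
38 | tandyukisin C, (2Z)-5-{[(1S,2S,4aR,5S,6R,8R,8aS)-2-[(2R)-butan-2-yl]-6-hydroxy-1-(3-hydroxypropanoyl)-1,8-dimethyl-1,2,4a,5,6,7,8,8a-octahydronaphthalen-5-yl]oxy}-3-methyl-5-oxopent-2-enoic acid | CC[C@@H](C)[C@H]1C=C[C@H]2[C@H](OC(=O)C/C(C)=C\C(=O)O)[C@H](O)C[C@@H](C)[C@@H]2[C@@]1(C)C(=O)CCO | target

**Step count**

Total: 24 steps. Longest linear sequence: 20 steps (1, 2, 3, 5, 6, 7, 10–21, 23, 24).

**Steps most likely to fail**

Step 16 (key step). The congested, tetrasubstituted ketene acetal may be consumed by C-silylation, hydrolysis or elimination before the all-equatorial lactone has flexed into the boat that the [3,3] shift demands. The fallback builds the quaternary centre by alkylation instead and sets out from lactone 22, which lacks the C1 methyl group. Enolisation and silylation (LDA, TBSCl, DMPU, −78 °C) should give the less hindered trisubstituted silyl ketene acetal F1. This should rearrange in toluene at 110 °C to the silyl ester F2, and dilute HCl would free the C1-unmethylated ring A acid F3, whose C1 is only tertiary. Double deprotonation of F3 (LDA 2.2 equiv, THF/DMPU, 0 °C) and methylation with MeI are expected to occur on the face of the exocyclic enediolate anti to the axial C2 sec-butyl group. This places the methyl trans to sec-butyl and returns the route at 27.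

Step 5. Conjugate addition to the γ-branched iminium ion may be slower than hydrolysis of the ketene thioacetal, or the C8 centre may erode the facial control of the catalyst. The fallback sets out from alcohol 3. It is oxidised to 4 (Swern) and condensed with diallyl malonate (TiCl4, pyridine, THF, 0 °C) to diallyl 2-[(2R)-2-methylpent-4-en-1-ylidene]propanedioate F4. A copper(II)–bis(oxazoline)-catalysed Mukaiyama–Michael addition of 7 ([Cu(t-Bu-box)](SbF6)2 10 mol %, (CF3)2CHOH, PhMe/CH2Cl2, −78 °C; ligand enantiomer chosen for the 3S adduct) should then give the differentiated glutarate, diallyl 2-[(3S,4R)-1-(tert-butylsulfanyl)-4-methyl-1-oxohept-6-en-3-yl]propanedioate F5. Pd(PPh3)4 and morpholine would remove both allyl esters to give the malonic acid F6, which should lose CO2 in toluene at 100 °C and return the route at 9.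

Step 21. Osmylation may take place on the C8a–H face of the C5=C6 bond, since only the pseudo-equatorial C4a–C4 bond tells the two faces apart. The fallback sets out from 32 and uses the Woodward cis-hydroxylation. Iodine and silver acetate in acetic acid should form the iodonium ion on that same, more accessible face, and acetate opens it trans-diaxially to the 5-iodo-6-acetate F7. Warming with wet acetic acid (50 °C) lets the acetate displace iodide through an acetoxonium ion, so both oxygens end on the C4a–H face in the hydroxy acetate F8 (6-O-acetate drawn; its 5-O isomer behaves alike). Methanolysis (K2CO3, MeOH, 0 °C) returns the route at 33.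

**Further compounds**

F1 | step 16 | tert-butyl({(2R,3S,4S)-3-ethenyl-2-[(1E,3R)-3-methylpent-1-en-1-yl]-4-[(2R)-pent-4-en-2-yl]-3,4-dihydro-2H-pyran-6-yl}oxy)dimethylsilane | CC[C@@H](C)/C=C/[C@@H]1[C@@H](C=C)[C@H]([C@H](C)CC=C)C=C(O[Si](C)(C)C(C)(C)C)O1
F2 | step 16 | tert-butyldimethylsilyl (1S,2S,5R,6S)-2-[(2R)-butan-2-yl]-5-ethenyl-6-[(2R)-pent-4-en-2-yl]cyclohex-3-ene-1-carboxylate | CC[C@@H](C)[C@H]1C=C[C@@H](C=C)[C@H]([C@H](C)CC=C)[C@H]1C(=O)O[Si](C)(C)C(C)(C)C
F3 | step 16 | (1S,2S,5R,6S)-2-[(2R)-butan-2-yl]-5-ethenyl-6-[(2R)-pent-4-en-2-yl]cyclohex-3-ene-1-carboxylic acid | CC[C@@H](C)[C@H]1C=C[C@@H](C=C)[C@H]([C@H](C)CC=C)[C@H]1C(=O)O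
F4 | step 5 | diallyl 2-[(2R)-2-methylpent-4-en-1-ylidene]propanedioate | C=CCOC(=O)C(=C[C@H](C)CC=C)C(=O)OCC=C
F5 | step 5 | diallyl 2-[(3S,4R)-1-(tert-butylsulfanyl)-4-methyl-1-oxohept-6-en-3-yl]propanedioate | CC(C)(C)SC(=O)C[C@H](C(C(=O)OCC=C)C(=O)OCC=C)[C@H](C)CC=C
F6 | step 5 | 2-[(3S,4R)-1-(tert-butylsulfanyl)-4-methyl-1-oxohept-6-en-3-yl]propanedioic acid | CC(C)(C)SC(=O)C[C@H](C(C(=O)O)C(=O)O)[C@H](C)CC=C
F7 | step 21 | 5-iodo-6-acetate of 32 (iodine on the C8a–H face at C5, acetoxy on the C4a–H face at C6) | CC[C@@H](C)[C@H]1C=C[C@H]2[C@@H](I)[C@H](OC(C)=O)C[C@@H](C)[C@@H]2[C@@]1(C)C(=O)CCO[Si](C)(C)C(C)(C)C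
F8 | step 21 | 6-O-acetate of diol 33 | CC[C@@H](C)[C@H]1C=C[C@H]2[C@H](O)[C@H](OC(C)=O)C[C@@H](C)[C@@H]2[C@@]1(C)C(=O)CCO[Si](C)(C)C(C)(C)C
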